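Monday's run, with 60 mM of free base, keeps 14.4% of its electrophile after 6.00 d, and Tuesday's run, with 15 mM, keeps 18.4%, so a change of free base by a factor of 4.00 moves that reading by 4 percentage points.

| setting | Tuesday's | Monday's | Saturday's | flask |
|---|---|---|---|---|
| electrophile | 20 mM | 20 mM | 30 mM | 20 mM |
| free base | 15 mM | 60 mM | 30 mM | 30.0 mM |
| protonated nucleophile | 60 mM | 60 mM | 60 mM | 60.0 mM |
| remark | run made earlier | run made earlier | run made earlier |  |
| time |  |  |  | 10 d |

| run | time / d | electrophile / % | target / % |
|---|---|---|---|
| Tuesday's | 1.67 | 61.1 | 37.9 |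
| Tuesday's | 3.00 | 40.7 | 54.7 |
| Tuesday's | 5.00 | 23.5 | 69.6 |
| Tuesday's | 6.00 | 18.4 | 72.9 |
| Monday's | 0.833 | 75.1 | 24.9 |
| Monday's | 2.00 | 50.0 | 46.3 |
| Monday's | 4.00 | 27.9 | 67.1 |
| Monday's | 6.00 | 14.4 | 77.1 |
| Saturday's | 0.833 | 78.4 | 20.7 |
| Saturday's | 2.00 | 57.3 | 40.4 |
| Saturday's | 4.00 | 36.3 | 59.9 |
| Saturday's | 6.00 | 21.4 | 69.4 |

(standard deviation of a reading: 0.5 percentage points)

- part of the electrophile that has reacted at 10 d
- share of the unused nucleophile that is free and not bound as protonated nucleophile, at 10 d

- the earlier runs do not show how much of nucleophile is bound; that part of a forecast is a guess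

1. The bench rule is pseudo-first-order decay: the electrophile loses the same fraction each day, and its decay number k is ln(charged/left) divided by the time, which at the last reading gives 0.282 d⁻¹ for Tuesday's run and 0.323 d⁻¹ for Monday's.

2. The asked flask holds twice Tuesday's free base and half Monday's, with the same electrophile and protonated nucleophile, so its decay number is taken as 0.302 d⁻¹, k_f, the geometric mean of the two runs' decay numbers.

3. The rule has a border if, as supposed here, one free base is taken per electrophile reacted: the crossing comes where the used fraction of the electrophile equals r, charged free base over charged electrophile. Tuesday's r of 0.750 puts it at 25.0% left, and the readings of that run show k falling from 0.295 d⁻¹ at the start to 0.245 d⁻¹ past it. Monday's r of 3.00 shows 0.344 d⁻¹ and then 0.331 d⁻¹.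

4. The asked flask has r of 1.50, so on that supposition its free base outlasts its electrophile, and k_f is reckoned to leave 4.89% of its electrophile at 10 d, that is 95.1% reacted. For the free share this reckoning gives no figure.

5. The forecast, which sees “a very weak base dependence”, says 94% reacted, against 95.1% reckoned here, and 15% free.

6. The flask gives 94.5% reacted and 1.98% free.

    electrophile + nucleophile → acid set free + target (k = 14.1 M⁻¹ h⁻¹)
    nucleophile + acid set free ⇌ protonated nucleophile, settled at all times (K = 30000 M⁻¹)
    acid set free + free base ⇌ salt of the base (K = 33000 M⁻¹, k = 3.28 M⁻¹ h⁻¹)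
    acid set free + target → side product (k = 0.693 M⁻¹ h⁻¹)
    crystals ⇌ acid set free, rate k5*(cs5 - [acid set free]) while solid is left; crystals form when [acid set free] > cs5 (solubility = 1.70 mM, k = 0.664 h⁻¹)

At 10.0 d the flask still holds 26% of its free base, against 5.5% of its electrophile. Read back, its reacted part is an average decay number of 0.290 d⁻¹, beside k_f of 0.302 d⁻¹. For the neighbour with 100 mM of protonated nucleophile, k_f multiplied, as a supposition, by the ratio of charges, 1.67, is reckoned to leave 0.653% of the electrophile, and that neighbour keeps 0.52%.

(The earlier runs and the new flask were generated by integration with constants of no real substance, and the scatter is random.)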